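The decalin is taken apart at C6–C7 and at the ring-fusion bond C5–C10, so both rings open into one chain. This is possible because C5, the methyl-bearing quaternary carbon, lies next to C4 (a ketone in disguise that later carries C15), while C8 is a carbonyl carbon between C7 and C9: ring B is the adduct of a C7–C10 2-silyloxydiene and a C5=C6 isopropenyl ketone joined through C1–C3. One enantioselective intramolecular Diels–Alder reaction closes rings A and B, sets C5 and leaves a C8=C9 enol ether for oxidation at C9. Its precursor is an open-chain (E)-trienone with a triisopropylsilyl dienol ether, freed from a Weinreb amide just before use.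

Key step: step 5

Numbering: target numbering throughout (ring A = C1–C5 and C10; ring B = C5–C10; C14 = methyl on C5; C15 = methyl on C4; C11–C13 = isopropylidene on C7). "Octal" names mean the octahydronaphthalene core with this numbering. The target is (3R,4R,5R) with both side-chain alkenes Z.

Assumption: both antipodes of the diphenylprolinol-derived o-tolyl oxazaborolidine are available; the sense of induction is not secured by precedent for an α-methyl vinyl ketone and would be checked on the adduct, and the route is written for whichever antipode gives the (5S,10R) adduct.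

Step 1
Reactants: 1 hex-5-enoyl chloride; 2 N,O-dimethylhydroxylamine hydrochloride
Product: 3 N-methoxy-N-methylhex-5-enamide
Conditions: pyridine (2.2 equiv), CH2Cl2, 0 °C → rt
Reagents that add atoms: none
Why: Schotten–Baumann-type N-acylation gives the Weinreb amide, which carries the future C4 carbonyl in a form that is neither enolised nor attacked in the next two steps.

Step 2
Reactants: 3 N-methoxy-N-methylhex-5-enamide; 4 methyl vinyl ketone
Product: 5 (5E)-N-methoxy-N-methyl-7-oxooct-5-enamide
Conditions: 4 (3 equiv), second-generation Grubbs catalyst RuCl2(=CHPh)(PCy3)(H2IMes) (2 mol %), CH2Cl2, 40 °C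
Reagents that add atoms: none
Why: Olefin cross-metathesis of a terminal alkene with an electron-poor vinyl ketone should give the (E)-enone selectively and releases only ethylene.

Step 3
Reactants: 5 (5E)-N-methoxy-N-methyl-7-oxooct-5-enamide
Product: 6 (5E)-N-methoxy-N-methyl-7-[(triisopropylsilyl)oxy]octa-5,7-dienamide
Conditions: TIPSOTf (1.2 equiv), Et3N (2 equiv), CH2Cl2, 0 °C
Reagents that add atoms: triisopropylsilyl trifluoromethanesulfonate, CC(C)[Si](OS(=O)(=O)C(F)(F)F)(C(C)C)C(C)C
Why: Soft enolisation (silyl triflate and tertiary amine) removes a proton from the α′-methyl of the enone and gives the 2-silyloxydiene with the E alkene kept, while the much less acidic amide α-CH2 is left alone, so no second ketone competes at this stage.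

Step 4
Reactants: 6 (5E)-N-methoxy-N-methyl-7-[(triisopropylsilyl)oxy]octa-5,7-dienamide; 7 isopropenylmagnesium bromide
Product: 9 (7E)-2-methyl-9-[(triisopropylsilyl)oxy]deca-1,7,9-trien-3-one, via bromomagnesium hemiaminal chelate 8 (not isolated)
Conditions: 7 (1.5 equiv), THF, −40 → 0 °C; cold pH 7 phosphate buffer; crude 9 kept below 0 °C and used at once
Reagents that add atoms: none
Why: Weinreb ketone synthesis, in which the stable magnesium chelate prevents over-addition and keeps the dienophile masked until the cold neutral quench, so the isopropenyl ketone is freed only immediately before the cycloaddition.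

Step 5
Reactants: 9 (7E)-2-methyl-9-[(triisopropylsilyl)oxy]deca-1,7,9-trien-3-one
Product: 10 cis-fused (5S,10R)-5-methyl-8-[(triisopropylsilyl)oxy]octal-8-en-4-one
Conditions: o-tolyl oxazaborolidine [3,3-diphenyl-1-(2-methylphenyl)tetrahydro-1H,3H-pyrrolo[1,2-c][1,3,2]oxazaborole] (20 mol %, as whichever enantiomer delivers 10), Tf2NH (18 mol %), CH2Cl2, −78 → −40 °C; Et3N quench
Reagents that add atoms: none
Why: The cationic oxazaborolidinium binds the only ketone (C4=O) and activates the C5=C6 isopropenyl unit, and the 2-silyloxydiene then adds in a concerted, asynchronous normal-demand [4+2] in which its nucleophilic terminus C7 bonds to the β-carbon C6 slightly ahead of C10–C5. The closest known reaction types are the oxazaborolidinium-catalysed Diels–Alder reaction of 2-(trialkylsilyloxy)dienes with enones and the intramolecular Diels–Alder reaction of deca-1,7,9-trien-3-ones. Ring B closes as the cyclohexene made by the cycloaddition itself, and ring A closes in the same event as a six-membered carbocycle because the C1–C3 chain and the C4 carbonyl tie C10 to C5 (fused mode). C5 is set by the face of the dienophile that the catalyst leaves open; C10 follows from the E diene and the endo position of the catalyst-bound tether carbonyl, which should give the cis ring fusion. Only enantioface selectivity at C5=C6 is needed, since C10 is later made trigonal and the regiochemistry is fixed by the tether and by matched polarity; the substrate helps through the single Lewis-basic carbonyl sitting directly on the dienophile, the α-methyl group that slows the uncatalysed cyclisation at −78 °C, and the bulky, acid-tolerant triisopropylsilyl enol ether.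

Step 6
Reactants: 10 cis-fused (5S,10R)-5-methyl-8-[(triisopropylsilyl)oxy]octal-8-en-4-one
Product: 12 (5S,10R)-5-methyl-8-[(triisopropylsilyl)oxy]octala-3,8-dien-4-yl trifluoromethanesulfonate, via potassium enolate 11 (not isolated)
Conditions: KN(SiMe3)2 (1.2 equiv), THF, −78 °C; PhNTf2 (1.3 equiv), −78 → 0 °C
Reagents that add atoms: N-phenylbis(trifluoromethanesulfonimide), O=S(=O)(N(c1ccccc1)S(=O)(=O)C(F)(F)F)C(F)(F)F
Why: With C8 still masked as its enol ether and C5 quaternary, only the C3–C4 enolate can form, and it is O-sulfonylated by PhNTf2 (enol triflate formation).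

Step 7
Reactants: 12 (5S,10R)-5-methyl-8-[(triisopropylsilyl)oxy]octala-3,8-dien-4-yl trifluoromethanesulfonate; 13 methylmagnesium bromide
Product: 14 (5S,10R)-4,5-dimethyl-8-[(triisopropylsilyl)oxy]octala-3,8-diene
Conditions: 13 (1.5 equiv), Fe(acac)3 (5 mol %), THF/NMP, −30 → 0 °C
Reagents that add atoms: none
Why: Iron-catalysed Kumada-type cross-coupling of an alkenyl triflate with MeMgBr installs C15 on C4 and leaves the silyl enol ether untouched.

Step 8
Reactants: 14 (5S,10R)-4,5-dimethyl-8-[(triisopropylsilyl)oxy]octala-3,8-diene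
Product: 17 9-hydroxy-4,5-dimethyloctal-3-en-8-one, via silyloxy epoxide 15 (not isolated), via α-silyloxy ketone 16 (not isolated)
Conditions: mCPBA (1.05 equiv), NaHCO3, CH2Cl2, −20 °C; then HF·pyridine, THF, 0 °C
Reagents that add atoms: 3-chloroperbenzoic acid, OOC(=O)c1cccc(Cl)c1
Why: Rubottom oxidation, in which the electron-rich silyl enol ether is epoxidised much faster than the hindered C3=C4 alkene, the silyloxy epoxide rearranges with silyl shift and fluoride frees the C9 hydroxyl, whose configuration does not matter because C9 becomes trigonal in the next step.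

Step 9
Reactants: 17 9-hydroxy-4,5-dimethyloctal-3-en-8-one
Product: 19 (5R)-9-hydroxy-4,5-dimethyloctala-3,9-dien-8-one, via 8,9-diketone 18 (not isolated)
Conditions: Dess–Martin periodinane (1.3 equiv), NaHCO3, CH2Cl2, 0 °C → rt; Et3N (cat.) on work-up
Reagents that add atoms: none
Why: Dess–Martin oxidation of the acyloin gives the 8,9-diketone, which should enolise toward the more substituted C10 as 3,4-diketo steroids do (4-hydroxy-4-en-3-ones), so C10 becomes trigonal, either ring-fusion isomer converges, and the C14 methyl is locked axial on ring A before C3=C4 is functionalised.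

Step 10
Reactants: 19 (5R)-9-hydroxy-4,5-dimethyloctala-3,9-dien-8-one
Product: 20 (5R)-4,5-dimethyl-9-[(triisopropylsilyl)oxy]octala-3,9-dien-8-one
Conditions: TIPSOTf (1.1 equiv), 2,6-lutidine (1.5 equiv), CH2Cl2, −78 → 0 °C
Reagents that add atoms: triisopropylsilyl trifluoromethanesulfonate, CC(C)[Si](OS(=O)(=O)C(F)(F)F)(C(C)C)C(C)C
Why: O-Silylation of the acidic enol hydroxyl with a silyl triflate and a hindered pyridine base protects the diosphenol without any C–H deprotonation, so the enol stays at C9=C10.

Step 11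
Reactants: 20 (5R)-4,5-dimethyl-9-[(triisopropylsilyl)oxy]octala-3,9-dien-8-one
Product: 22 (3R,4R,5R)-4,5-dimethyl-9-[(triisopropylsilyl)oxy]octal-9-ene-3,8-diol, via alkylborane adduct 21 (not isolated)
Conditions: BH3·THF (3 equiv), THF, 0 °C → rt; then NaBO3·4H2O, THF/H2O, rt
Reagents that add atoms: sodium perborate (oxygen on C3), [Na+].[O-]OB=O
Why: Hydroboration–oxidation, in which borane adds syn across C3=C4 with boron on the less substituted C3 and from the α face, anti to the axial C14 methyl (as in Δ5-steroids), so that oxidation with retention sets C3–OH and C4–H (C15 cis to C14, oxygen trans to C15); the C8 ketone is reduced at the same time to an allylic alcohol of no stereochemical consequence and the hindered tetrasubstituted enol ether should be left alone.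

Step 12
Reactants: 22 (3R,4R,5R)-4,5-dimethyl-9-[(triisopropylsilyl)oxy]octal-9-ene-3,8-diol
Product: 23 (3R,4R,5R)-3-hydroxy-4,5-dimethyl-9-[(triisopropylsilyl)oxy]octal-9-en-8-one
Conditions: MnO2 (20 equiv), CH2Cl2, rt
Reagents that add atoms: none
Why: MnO2 oxidises the allylic C8 alcohol back to the enone chemoselectively and leaves the saturated secondary C3 alcohol untouched.

Step 13
Reactants: 23 (3R,4R,5R)-3-hydroxy-4,5-dimethyl-9-[(triisopropylsilyl)oxy]octal-9-en-8-one; 24 acetone
Product: 26 (3R,4R,5R)-3-hydroxy-7-(2-hydroxypropan-2-yl)-4,5-dimethyl-9-[(triisopropylsilyl)oxy]octal-9-en-8-one, via dilithium alkoxide enolate 25 (not isolated)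
Conditions: LiN(i-Pr)2 (2.3 equiv), THF, −78 °C; 24 (3 equiv), −78 °C; AcOH, −78 °C
Reagents that add atoms: none
Why: Directed aldol addition, in which the C3 alkoxide forms first, the kinetic α′ proton at C7 (the only α-CH2) is removed next and the enolate adds to acetone, the configuration at C7 being irrelevant because it becomes trigonal.

Step 14
Reactants: 26 (3R,4R,5R)-3-hydroxy-7-(2-hydroxypropan-2-yl)-4,5-dimethyl-9-[(triisopropylsilyl)oxy]octal-9-en-8-one
Product: 27 (3R,4R,5R)-3-hydroxy-4,5-dimethyl-7-(propan-2-ylidene)-9-[(triisopropylsilyl)oxy]octal-9-en-8-one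
Conditions: Martin sulfurane Ph2S[OC(CF3)2Ph]2 (1.5 equiv), CH2Cl2, 0 °C → rt
Reagents that add atoms: none
Why: Martin sulfurane dehydrates the tertiary carbinol quickly with loss of the acidic C7 hydrogen to give the conjugated isopropylidene ketone, whereas the equatorial secondary C3 alcohol has no antiperiplanar hydrogen, only exchanges reversibly and is recovered.

Step 15
Reactants: 28 4-methylfuran-2(5H)-one
Product: 30 4-methoxybenzyl (Z)-4-hydroxy-3-methylbut-2-enoate, via sodium hydroxy carboxylate 29 (not isolated)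
Conditions: NaOH (1.0 equiv), MeOH/H2O, rt; evaporate; 4-methoxybenzyl chloride (1.1 equiv), NaI (cat.), DMF, rt
Reagents that add atoms: sodium hydroxide, [Na+].[OH-]; 4-methoxybenzyl chloride, COc1ccc(CCl)cc1
Why: Saponification of the butenolide keeps the ring-enforced Z geometry, and SN2 O-alkylation of the carboxylate gives the ester without acidification, so the hydroxy acid is never free to relactonise.

Step 16
Reactants: 30 4-methoxybenzyl (Z)-4-hydroxy-3-methylbut-2-enoate; 31 angelic acid
Product: 32 4-methoxybenzyl (Z)-3-methyl-4-{[(Z)-2-methylbut-2-enoyl]oxy}but-2-enoate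
Conditions: PPh3, DIAD, THF, 0 °C
Reagents that add atoms: none
Why: Mitsunobu esterification activates the primary allylic alcohol and not the angeloyl carbonyl, so the angelate is introduced without Z-to-E isomerisation to tiglate.

Step 17
Reactants: 32 4-methoxybenzyl (Z)-3-methyl-4-{[(Z)-2-methylbut-2-enoyl]oxy}but-2-enoate
Product: 33 (Z)-3-methyl-4-{[(Z)-2-methylbut-2-enoyl]oxy}but-2-enoic acid
Conditions: TFA, anisole, CH2Cl2, 0 °C
Reagents that add atoms: none
Why: Acidolysis of the 4-methoxybenzyl ester (SN1 cleavage with anisole as cation trap) frees the acid under non-basic conditions that leave both enoate esters and both Z alkenes intact.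

Step 18
Reactants: 27 (3R,4R,5R)-3-hydroxy-4,5-dimethyl-7-(propan-2-ylidene)-9-[(triisopropylsilyl)oxy]octal-9-en-8-one; 33 (Z)-3-methyl-4-{[(Z)-2-methylbut-2-enoyl]oxy}but-2-enoic acid
Product: 35 (3R,4R,5R)-4,5-dimethyl-8-oxo-7-(propan-2-ylidene)-9-[(triisopropylsilyl)oxy]octal-9-en-3-yl (Z)-3-methyl-4-{[(Z)-2-methylbut-2-enoyl]oxy}but-2-enoate, via mixed anhydride 34 (not isolated)
Conditions: 2,4,6-trichlorobenzoyl chloride, Et3N, toluene, rt; then 27, DMAP, rt
Reagents that add atoms: none
Why: Yamaguchi esterification, in which DMAP attacks the mixed anhydride at the less hindered enoyl carbonyl and the acylpyridinium acylates the equatorial C3 hydroxyl with retention at C3.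

Step 19
Reactants: 35 (3R,4R,5R)-4,5-dimethyl-8-oxo-7-(propan-2-ylidene)-9-[(triisopropylsilyl)oxy]octal-9-en-3-yl (Z)-3-methyl-4-{[(Z)-2-methylbut-2-enoyl]oxy}but-2-enoate
Product: 36 (3R,4R,5R)-9-hydroxy-4,5-dimethyl-8-oxo-7-(propan-2-ylidene)octal-9-en-3-yl (Z)-3-methyl-4-{[(Z)-2-methylbut-2-enoyl]oxy}but-2-enoate
Conditions: HF·pyridine, pyridine/THF, 0 °C
Reagents that add atoms: none
Why: Fluoride-mediated cleavage of the enol silyl ether under buffered, weakly acidic conditions frees the diosphenol, the only possible enol of the 8,9-diketone because C7 is fully substituted, without touching the esters.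

Compound list
1 | hex-5-enoyl chloride | C=CCCCC(=O)Cl | starting material
2 | N,O-dimethylhydroxylamine hydrochloride | CNOC.Cl | starting material
3 | N-methoxy-N-methylhex-5-enamide | C=CCCCC(=O)N(C)OC | intermediate
4 | methyl vinyl ketone (but-3-en-2-one) | CC(=O)C=C | starting material
5 | (5E)-N-methoxy-N-methyl-7-oxooct-5-enamide | CC(=O)/C=C/CCCC(=O)N(C)OC | intermediate
6 | (5E)-N-methoxy-N-methyl-7-[(triisopropylsilyl)oxy]octa-5,7-dienamide | C=C(O[Si](C(C)C)(C(C)C)C(C)C)/C=C/CCCC(=O)N(C)OC | intermediate
7 | isopropenylmagnesium bromide | CC(=C)[Mg]Br | starting material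
8 | bromomagnesium hemiaminal chelate (tetrahedral adduct of 6 and 7) | C=C(C)C(O[Mg]Br)(N(C)OC)CCC/C=C/C(=C)O[Si](C(C)C)(C(C)C)C(C)C | intermediate (not isolated)
9 | (7E)-2-methyl-9-[(triisopropylsilyl)oxy]deca-1,7,9-trien-3-one (key-step precursor) | C=C(C)C(=O)CCC/C=C/C(=C)O[Si](C(C)C)(C(C)C)C(C)C | intermediate
10 | cis-fused (5S,10R)-5-methyl-8-[(triisopropylsilyl)oxy]octal-8-en-4-one; (4aR,8aS)-8a-methyl-6-[(triisopropylsilyl)oxy]-3,4,4a,7,8,8a-hexahydronaphthalen-1(2H)-one (key-step product; H10 and C14 cis) | O=C1CCC[C@@H]2C=C(O[Si](C(C)C)(C(C)C)C(C)C)CC[C@]12C | intermediate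
11 | potassium C3–C4 enolate of 10 | [K+].[O-]C1=CCC[C@@H]2C=C(O[Si](C(C)C)(C(C)C)C(C)C)CC[C@]12C | intermediate (not isolated)
12 | (5S,10R)-5-methyl-8-[(triisopropylsilyl)oxy]octala-3,8-dien-4-yl trifluoromethanesulfonate | O=S(=O)(OC1=CCC[C@@H]2C=C(O[Si](C(C)C)(C(C)C)C(C)C)CC[C@]12C)C(F)(F)F | intermediate
13 | methylmagnesium bromide | C[Mg]Br | starting material
14 | (5S,10R)-4,5-dimethyl-8-[(triisopropylsilyl)oxy]octala-3,8-diene | CC1=CCC[C@@H]2C=C(O[Si](C(C)C)(C(C)C)C(C)C)CC[C@]12C | intermediate
15 | 8,9-epoxy-4,5-dimethyl-8-[(triisopropylsilyl)oxy]octal-3-ene (C5, C10 as in 14; epoxide face not controlled) | CC1=CCC[C@@H]2C3OC3(O[Si](C(C)C)(C(C)C)C(C)C)CC[C@]12C | intermediate (not isolated)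
16 | 4,5-dimethyl-9-[(triisopropylsilyl)oxy]octal-3-en-8-one (C5, C10 as in 14; C9 epimers) | CC1=CCC[C@@H]2C(O[Si](C(C)C)(C(C)C)C(C)C)C(=O)CC[C@]12C | intermediate (not isolated)
17 | 9-hydroxy-4,5-dimethyloctal-3-en-8-one (C5, C10 as in 14; C9 epimers) | CC1=CCC[C@@H]2C(O)C(=O)CC[C@]12C | intermediate
18 | 4,5-dimethyloctal-3-ene-8,9-dione (C5, C10 as in 14) | CC1=CCC[C@@H]2C(=O)C(=O)CC[C@]12C | intermediate (not isolated)
19 | (5R)-9-hydroxy-4,5-dimethyloctala-3,9-dien-8-one (diosphenol) | CC1=CCCC2=C(O)C(=O)CC[C@]12C | intermediate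
20 | (5R)-4,5-dimethyl-9-[(triisopropylsilyl)oxy]octala-3,9-dien-8-one | CC1=CCCC2=C(O[Si](C(C)C)(C(C)C)C(C)C)C(=O)CC[C@]12C | intermediate
21 | alkylborane adduct: BH2 on C3 (α), H on C4 (α), O–BH2 on C8 (C3, C4, C5 as in 22; C8 epimers) | B[C@@H]1CCC2=C(O[Si](C(C)C)(C(C)C)C(C)C)C(OB)CC[C@]2(C)[C@H]1C | intermediate (not isolated)
22 | (3R,4R,5R)-4,5-dimethyl-9-[(triisopropylsilyl)oxy]octal-9-ene-3,8-diol (C8 epimers) | O[C@@H]1CCC2=C(O[Si](C(C)C)(C(C)C)C(C)C)C(O)CC[C@]2(C)[C@H]1C | intermediate
23 | (3R,4R,5R)-3-hydroxy-4,5-dimethyl-9-[(triisopropylsilyl)oxy]octal-9-en-8-one | O[C@@H]1CCC2=C(O[Si](C(C)C)(C(C)C)C(C)C)C(=O)CC[C@]2(C)[C@H]1C | intermediate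
24 | acetone | CC(C)=O | starting material
25 | dilithium C3-alkoxide C7–C8 enolate of 23 | [Li+].[Li+].[O-][C@@H]1CCC2=C(O[Si](C(C)C)(C(C)C)C(C)C)C([O-])=CC[C@]2(C)[C@H]1C | intermediate (not isolated)
26 | (3R,4R,5R)-3-hydroxy-7-(2-hydroxypropan-2-yl)-4,5-dimethyl-9-[(triisopropylsilyl)oxy]octal-9-en-8-one (C7 epimers) | O[C@@H]1CCC2=C(O[Si](C(C)C)(C(C)C)C(C)C)C(=O)C(C(C)(C)O)C[C@]2(C)[C@H]1C | intermediate
27 | (3R,4R,5R)-3-hydroxy-4,5-dimethyl-7-(propan-2-ylidene)-9-[(triisopropylsilyl)oxy]octal-9-en-8-one | O[C@@H]1CCC2=C(O[Si](C(C)C)(C(C)C)C(C)C)C(=O)C(=C(C)C)C[C@]2(C)[C@H]1C | intermediate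
28 | 4-methylfuran-2(5H)-one | CC1=CC(=O)OC1 | starting material
29 | sodium (Z)-4-hydroxy-3-methylbut-2-enoate | [Na+].[O-]C(=O)/C=C(/C)CO | intermediate (not isolated)
30 | 4-methoxybenzyl (Z)-4-hydroxy-3-methylbut-2-enoate | COc1ccc(COC(=O)/C=C(/C)CO)cc1 | intermediate
31 | angelic acid, (Z)-2-methylbut-2-enoic acid | C/C=C(/C)C(=O)O | starting material
32 | 4-methoxybenzyl (Z)-3-methyl-4-{[(Z)-2-methylbut-2-enoyl]oxy}but-2-enoate | C/C=C(/C)C(=O)OC/C(C)=C\C(=O)OCc1ccc(OC)cc1 | intermediate
33 | (Z)-3-methyl-4-{[(Z)-2-methylbut-2-enoyl]oxy}but-2-enoic acid | C/C=C(/C)C(=O)OC/C(C)=C\C(=O)O | intermediate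
34 | mixed anhydride of 33 with 2,4,6-trichlorobenzoic acid | C/C=C(/C)C(=O)OC/C(C)=C\C(=O)OC(=O)c1c(Cl)cc(Cl)cc1Cl | intermediate (not isolated)
35 | (3R,4R,5R)-4,5-dimethyl-8-oxo-7-(propan-2-ylidene)-9-[(triisopropylsilyl)oxy]octal-9-en-3-yl (Z)-3-methyl-4-{[(Z)-2-methylbut-2-enoyl]oxy}but-2-enoate | C/C=C(/C)C(=O)OC/C(C)=C\C(=O)O[C@@H]1CCC2=C(O[Si](C(C)C)(C(C)C)C(C)C)C(=O)C(=C(C)C)C[C@]2(C)[C@H]1C | intermediate
36 | CNP0228871.1, (3R,4R,5R)-9-hydroxy-4,5-dimethyl-8-oxo-7-(propan-2-ylidene)octal-9-en-3-yl (Z)-3-methyl-4-{[(Z)-2-methylbut-2-enoyl]oxy}but-2-enoate | C/C=C(/C)C(=O)OC/C(C)=C\C(=O)O[C@@H]1CCC2=C(O)C(=O)C(=C(C)C)C[C@]2(C)[C@H]1C | target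

Total step count: 19. Longest linear sequence: 16 steps (steps 1–14, 18, 19); the side-chain acid 33 takes 3 steps (15–17).

Steps most likely to fail

Step 5. The enantioface discrimination may be weak, because an α-methyl vinyl ketone offers the catalyst no α-C–H contact of the kind that organises simpler enones, and 9 may partly cyclise thermally beside the catalysed pathway. Both processes lower the enantiomeric purity of 10; the cis/trans ratio at C10 is harmless. The fallback replaces asymmetric catalysis by resolution. It sets out from 9, which is cyclised with the achiral Lewis acid Me2AlCl (CH2Cl2, −78 °C) to give 10 together with its antipode F1 as the racemate. The two are separated by preparative chromatography on a chiral stationary phase (amylose tris(3,5-dimethylphenylcarbamate), supercritical CO2/2-propanol), and the route is rejoined at 10.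

Step 11. Chemoselectivity may be lost: the C8 alkoxyborane formed by ketone reduction may deliver hydride to the C9=C10 enol ether, the enone may be reduced in the 1,4 sense, and the silyl group may migrate from O9 to O8 during the basic oxidation. The fallback puts oxygen on C3 first and sets C4 by hydroxyl-directed hydrogenation, without borane. It sets out from 20. mCPBA (NaHCO3, CH2Cl2, 0 °C) epoxidises C3=C4 from the α face, anti to C14, to give the 3α,4α-epoxide F2. Diethylaluminium 2,2,6,6-tetramethylpiperidide, Et2Al(TMP), in excess (toluene, 0 °C; the ketone is carried as its aluminium enolate) isomerises it to the 3α-hydroxy-4(15)-methylene compound F3. Hydrogenation with [Ir(cod)(PCy3)(py)]PF6 (H2, CH2Cl2) delivers hydrogen to C4 from the face of the C3 hydroxyl and gives 23, where the route is rejoined; step 12 is then not needed.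

Step 18. Once 33 is turned into its carboxylate or an activated acyl species it may cyclise to butenolide 28 with loss of angelic acid, or lose its Z geometry by reversible γ-deprotonation, while acylation of the hindered secondary alcohol is slow. The fallback builds the side chain on the core and adds the angelate last. It sets out from 27 and 28. Butenolide 28 is opened with NaOH to 29 as in step 15 and silylated on both oxygens (TBSCl, imidazole, DMF) to the silyl ester silyl ether F4, whose silyl ester alone is cleaved (K2CO3, MeOH/THF/H2O) to the stable silyloxy acid F5. Yamaguchi coupling of F5 with 27 gives the silyloxy ester F6. PPTS in MeOH removes only the primary silyl ether and gives the hydroxy ester F7. Mitsunobu esterification of F7 with angelic acid 31 (PPh3, DIAD, THF, 0 °C) gives 35, where the route is rejoined.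

Further compounds
F1 | step 5 | antipode of 10, cis-fused (5R,10S)-5-methyl-8-[(triisopropylsilyl)oxy]octal-8-en-4-one | O=C1CCC[C@H]2C=C(O[Si](C(C)C)(C(C)C)C(C)C)CC[C@@]12C
F2 | step 11 | 3α,4α-epoxy-4,5-dimethyl-9-[(triisopropylsilyl)oxy]octal-9-en-8-one (C5 as in 20) | O1[C@@H]2CCC3=C(O[Si](C(C)C)(C(C)C)C(C)C)C(=O)CC[C@]3(C)[C@]12C
F3 | step 11 | 3α-hydroxy-5-methyl-4-methylidene-9-[(triisopropylsilyl)oxy]octal-9-en-8-one (C3, C5 as in 23) | O[C@@H]1CCC2=C(O[Si](C(C)C)(C(C)C)C(C)C)C(=O)CC[C@]2(C)C1=C
F4 | step 18 | tert-butyldimethylsilyl (Z)-4-[(tert-butyldimethylsilyl)oxy]-3-methylbut-2-enoate | CC(C)(C)[Si](C)(C)OC/C(C)=C\C(=O)O[Si](C)(C)C(C)(C)C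
F5 | step 18 | (Z)-4-[(tert-butyldimethylsilyl)oxy]-3-methylbut-2-enoic acid | CC(C)(C)[Si](C)(C)OC/C(C)=C\C(=O)O
F6 | step 18 | C3 ester of 27 with F5 | CC(C)(C)[Si](C)(C)OC/C(C)=C\C(=O)O[C@@H]1CCC2=C(O[Si](C(C)C)(C(C)C)C(C)C)C(=O)C(=C(C)C)C[C@]2(C)[C@H]1C
F7 | step 18 | C3 (Z)-4-hydroxy-3-methylbut-2-enoate of 27 | OC/C(C)=C\C(=O)O[C@@H]1CCC2=C(O[Si](C(C)C)(C(C)C)C(C)C)C(=O)C(=C(C)C)C[C@]2(C)[C@H]1C
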